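**Plan**
- Quinone numbering: C1 (C=O beside the furyl-bearing carbon C2), C3–H, C4 (C=O), C5–H, C6–H. The retrosynthesis cuts C4–C5 (carbonyl carbon to CH) first and reconnects C1 to C4 as a four-membered ring.
- Enabling feature: C1(O)–C2(furyl)=C3H–C4(O) is a four-carbon, 1,4-dioxygenated unit (an opened cyclobutenone from a squarate) and C5H=C6H is a bare vinyl group. The quinone ring is therefore the 6π-electrocyclisation product of the dienylketene released from a 3-furyl-4-hydroxy-4-vinylcyclobutenone.
- Further cuts, in order: furan C2–quinone C2 bond, ester C–O, prenyl C=C, carbinol C–CH2.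
- Forward: the furan ring is bought. The side chain is built by allylboration, cross-metathesis and acylation. The four-membered ring comes from diisopropyl squarate (reduction, vinyl addition, silylation). The halves are joined by furylmagnesium addition with 1,3-carbonyl transposition. Thermolysis turns the four-membered ring into the six-membered ring (hydroquinone), and Ag2O gives the quinone.
- Stereochemistry: the single (R) carbinol centre comes from reagent-controlled Brown allylboration (isopinocampheyl groups from (−)-α-pinene) and is carried through unchanged. The ring carbinol centre of the cyclobutenone is uncontrolled and is erased in the key step.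

Key step: step 8

Assumption: 1 and 5 are taken as catalogue compounds, and compounds 8 to 12 are used as racemates or diastereomer mixtures at the ring carbinol carbon, which the key step removes.

**Step 1**
Reactants: 1 5-bromofuran-3-carbaldehyde
Product: 2 (1R)-1-(5-bromofuran-3-yl)but-3-en-1-ol
Conditions: (+)-Ipc2B(allyl) [isopinocampheyl groups from (−)-α-pinene], Et2O, −78 °C; then NaOH, H2O2, H2O, 0 °C to rt
Reagents that add atoms: (+)-B-allyldiisopinocampheylborane, C=CCB([C@H]1C[C@H]2C[C@@H]([C@@H]1C)C2(C)C)[C@H]1C[C@H]2C[C@@H]([C@@H]1C)C2(C)C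
Why: Brown allylboration through a chair six-membered transition state, in which the isopinocampheyl groups from (−)-α-pinene should deliver the allyl group to the Re face of an aryl-type aldehyde and so set the (R) carbinol centre.

**Step 2**
Reactants: 2 (1R)-1-(5-bromofuran-3-yl)but-3-en-1-ol
Product: 3 (1R)-1-(5-bromofuran-3-yl)-4-methylpent-3-en-1-ol
Conditions: second-generation Grubbs catalyst (5 mol %), 2-methyl-2-butene/CH2Cl2, 40 °C
Reagents that add atoms: 2-methyl-2-butene, CC=C(C)C
Why: Olefin cross-metathesis of the terminal alkene with excess 2-methyl-2-butene should install the isopropylidene terminus with loss of propene, leaving the carbinol centre and the bromofuran untouched.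

**Step 3**
Reactants: 3 (1R)-1-(5-bromofuran-3-yl)-4-methylpent-3-en-1-ol
Product: 4 (1R)-1-(5-bromofuran-3-yl)-4-methylpent-3-en-1-yl 3-methylbutanoate
Conditions: isovaleryl chloride, pyridine, DMAP (cat.), CH2Cl2, 0 °C to rt
Reagents that add atoms: 3-methylbutanoyl chloride, CC(C)CC(=O)Cl
Why: Nucleophile-catalysed acylation of a secondary alcohol, with retention at the carbinol carbon because its C–O bond is not broken.

**Step 4**
Reactants: 5 diisopropyl squarate
Product: 7 3-isopropoxycyclobut-3-ene-1,2-dione, via hydroxycyclobutenone 6 (not isolated)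
Conditions: LiAlH(OtBu)3, THF, −78 to −20 °C; then conc. HCl (cat.), CH2Cl2, rt
Reagents that add atoms: water, O
Why: Mono-1,2-reduction of one squarate carbonyl by the bulky hydride, then acid-induced allylic ionisation of the carbinol with hydrolysis of the vinylogous ester (1,3-carbonyl transposition), should give the isopropyl semisquarate.

**Step 5**
Reactants: 7 3-isopropoxycyclobut-3-ene-1,2-dione
Product: 8 4-hydroxy-3-isopropoxy-4-vinylcyclobut-2-en-1-one (racemic)
Conditions: vinylmagnesium bromide (1.05 equiv), THF, −78 °C; aq. NH4Cl
Reagents that add atoms: vinylmagnesium bromide, C=C[Mg]Br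
Why: Grignard 1,2-addition should go to the ketone carbonyl attached to the isopropoxy-bearing carbon, because the other carbonyl is a deactivated vinylogous ester (the usual site selectivity of 3-alkoxycyclobutenediones); the new centre is racemic and is erased later.

**Step 6**
Reactants: 8 4-hydroxy-3-isopropoxy-4-vinylcyclobut-2-en-1-one
Product: 9 3-isopropoxy-4-(trimethylsilyloxy)-4-vinylcyclobut-2-en-1-one (racemic)
Conditions: TMSCl, imidazole, DMF, 0 °C
Reagents that add atoms: chlorotrimethylsilane, C[Si](C)(C)Cl
Why: Silylation masks the acidic tertiary hydroxyl so that the next organometallic adds to the carbonyl instead of being quenched or triggering alkoxide-accelerated ring opening.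

**Step 7**
Reactants: 4 (1R)-1-(5-bromofuran-3-yl)-4-methylpent-3-en-1-yl 3-methylbutanoate; 9 3-isopropoxy-4-(trimethylsilyloxy)-4-vinylcyclobut-2-en-1-one
Product: 12 (1R)-1-[5-(4-hydroxy-3-oxo-4-vinylcyclobut-1-en-1-yl)furan-3-yl]-4-methylpent-3-en-1-yl 3-methylbutanoate (two diastereomers at the ring carbinol carbon), via furylmagnesium chloride 10 (not isolated), via carbinol adduct 11 (not isolated)
Conditions: 4, i-PrMgCl·LiCl (1.1 equiv), THF, −15 °C; then 9, −40 to 0 °C; then 1 M HCl, THF, 0 °C
Reagents that add atoms: water, O
Why: Bromine–magnesium exchange at the furan α-carbon (functionalised Grignard formation, tolerant of a hindered ester at low temperature), 1,2-addition to the only carbonyl of vinylogous ester 9, and an acid-induced Stork–Danheiser-type 1,3-carbonyl transposition with loss of isopropanol and the TMS group should place the furyl group on ring C3 beside the carbinol carbon; a 1,4-addition–elimination would give the same constitution, since both carbons flank the carbinol carbon.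

**Step 8**
Reactants: 12 (1R)-1-[5-(4-hydroxy-3-oxo-4-vinylcyclobut-1-en-1-yl)furan-3-yl]-4-methylpent-3-en-1-yl 3-methylbutanoate
Product: 15 (1R)-1-[5-(2,5-dihydroxyphenyl)furan-3-yl]-4-methylpent-3-en-1-yl 3-methylbutanoate, via dienylketene 13 (not isolated), via cyclohexadienone 14 (not isolated)
Conditions: toluene (0.01 M, degassed), 110 °C
Reagents that add atoms: none
Why: Heating should open the cyclobutenone by conrotatory 4π electrocyclic cleavage of its C1–C4 bond to the (Z)-dienylketene 13, whose ketene carbon and vinyl terminus close by disrotatory 6π electrocyclisation to cyclohexa-2,4-dienone 14, which enolises to hydroquinone 15. The closest known reaction type is the Moore rearrangement of 4-alkenyl-4-hydroxycyclobutenones to hydroquinones, here with hydrogen at ring C2 and a 2-furyl group at ring C3. The six-membered ring closes in the 6π-electrocyclic mode, the new σ bond joining the ketene carbon to the CH2 terminus of the vinyl group; this is the C4–C5 bond in the quinone numbering of the plan. No stereocentre is created: the ring carbinol centre of 12 is destroyed, so both diastereomers converge, and the side-chain centre is not touched under neutral thermal conditions. The step needs torquoselectivity in the ring opening, secured by the donor hydroxyl on ring C4, which rotates outward and turns the vinyl group inward, cis to the ketenyl carbon; the regiochemistry (furyl beside the carbinol-derived oxygen, CH beside the ketene-derived oxygen) is fixed by the substitution of the four-membered ring. Intermolecular capture of the ketene is suppressed by high dilution in a non-nucleophilic solvent.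

**Step 9**
Reactants: 15 (1R)-1-[5-(2,5-dihydroxyphenyl)furan-3-yl]-4-methylpent-3-en-1-yl 3-methylbutanoate
Product: 16 (1R)-1-[5-(3,6-dioxocyclohexa-1,4-dien-1-yl)furan-3-yl]-4-methylpent-3-en-1-yl 3-methylbutanoate
Conditions: Ag2O, Na2SO4, Et2O, rt
Reagents that add atoms: none
Why: Two-electron oxidation of a hydroquinone to the p-benzoquinone by a mild heterogeneous oxidant that should leave the furan, the trisubstituted alkene, the ester and the carbinol centre alone.

**Compound list**
1 | 5-bromofuran-3-carbaldehyde | O=Cc1coc(Br)c1 | starting material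
2 | (1R)-1-(5-bromofuran-3-yl)but-3-en-1-ol | C=CC[C@@H](O)c1coc(Br)c1 | intermediate
3 | (1R)-1-(5-bromofuran-3-yl)-4-methylpent-3-en-1-ol | CC(C)=CC[C@@H](O)c1coc(Br)c1 | intermediate
4 | (1R)-1-(5-bromofuran-3-yl)-4-methylpent-3-en-1-yl 3-methylbutanoate | CC(C)=CC[C@@H](OC(=O)CC(C)C)c1coc(Br)c1 | intermediate
5 | diisopropyl squarate (3,4-diisopropoxycyclobut-3-ene-1,2-dione) | CC(C)OC1=C(OC(C)C)C(=O)C1=O | starting material
6 | 4-hydroxy-2,3-diisopropoxycyclobut-2-en-1-one (racemic, not isolated) | CC(C)OC1=C(OC(C)C)C(O)C1=O | intermediate
7 | 3-isopropoxycyclobut-3-ene-1,2-dione | CC(C)OC1=CC(=O)C1=O | intermediate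
8 | 4-hydroxy-3-isopropoxy-4-vinylcyclobut-2-en-1-one (racemic) | CC(C)OC1=CC(=O)C1(O)C=C | intermediate
9 | 3-isopropoxy-4-(trimethylsilyloxy)-4-vinylcyclobut-2-en-1-one (racemic) | CC(C)OC1=CC(=O)C1(C=C)O[Si](C)(C)C | intermediate
10 | {4-[(1R)-4-methyl-1-(3-methylbutanoyloxy)pent-3-en-1-yl]furan-2-yl}magnesium chloride, LiCl complex (not isolated) | CC(C)=CC[C@@H](OC(=O)CC(C)C)c1coc([Mg]Cl)c1 | intermediate
11 | (1R)-1-{5-[1-hydroxy-3-isopropoxy-4-(trimethylsilyloxy)-4-vinylcyclobut-2-en-1-yl]furan-3-yl}-4-methylpent-3-en-1-yl 3-methylbutanoate, present as its chloromagnesium alkoxide (not isolated) | CC(C)=CC[C@@H](OC(=O)CC(C)C)c1coc(C2(O)C=C(OC(C)C)C2(C=C)O[Si](C)(C)C)c1 | intermediate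
12 | (1R)-1-[5-(4-hydroxy-3-oxo-4-vinylcyclobut-1-en-1-yl)furan-3-yl]-4-methylpent-3-en-1-yl 3-methylbutanoate (two diastereomers at the ring carbinol carbon) | CC(C)=CC[C@@H](OC(=O)CC(C)C)c1coc(C2=CC(=O)C2(O)C=C)c1 | intermediate
13 | (1R)-1-{5-[(3Z)-4-hydroxy-1-oxohexa-1,3,5-trien-3-yl]furan-3-yl}-4-methylpent-3-en-1-yl 3-methylbutanoate (dienylketene, not isolated) | CC(C)=CC[C@@H](OC(=O)CC(C)C)c1coc(/C(C=C=O)=C(O)/C=C)c1 | intermediate
14 | (1R)-1-[5-(6-hydroxy-3-oxocyclohexa-1,5-dien-1-yl)furan-3-yl]-4-methylpent-3-en-1-yl 3-methylbutanoate (not isolated) | CC(C)=CC[C@@H](OC(=O)CC(C)C)c1coc(C2=CC(=O)CC=C2O)c1 | intermediate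
15 | (1R)-1-[5-(2,5-dihydroxyphenyl)furan-3-yl]-4-methylpent-3-en-1-yl 3-methylbutanoate | CC(C)=CC[C@@H](OC(=O)CC(C)C)c1coc(-c2cc(O)ccc2O)c1 | intermediate
16 | (1R)-1-[5-(3,6-dioxocyclohexa-1,4-dien-1-yl)furan-3-yl]-4-methylpent-3-en-1-yl 3-methylbutanoate | CC(C)=CC[C@@H](OC(=O)CC(C)C)c1coc(C2=CC(=O)C=CC2=O)c1 | target

**Step count and risks**
Total step count: 9. Longest linear sequence: 6 steps (steps 1, 2, 3, 7, 8, 9 from compound 1; the squarate branch, steps 4, 5, 6, then 7, 8, 9, is equally long).

Steps most likely to fail:

1. Step 7. The organomagnesium species may attack the isovalerate (ester cleavage or ketone formation) while the bromine–magnesium exchange is still slow, or may add sluggishly to the hindered vinylogous ester carbonyl. The fallback is an ester-free organolithium with late acylation. It sets out from compound 3: deprotonation with n-BuLi (1 equiv) and bromine–lithium exchange with t-BuLi (2 equiv) in THF at −78 °C should give the dilithio species F1. Addition of 9 at −78 °C and work-up with 1 M HCl should give 4-hydroxy-3-{4-[(1R)-1-hydroxy-4-methylpent-3-en-1-yl]furan-2-yl}-4-vinylcyclobut-2-en-1-one F2. Selective acylation of its secondary hydroxyl with isovaleric anhydride, Et3N and catalytic DMAP at −20 °C (the tertiary ring carbinol is expected to stay free) comes back to the route at compound 12.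

2. Step 8. Inward rotation of the hydroxyl with lactonisation of the ketene to a butenolide, or oligomerisation of the hydrogen-substituted ketene, may outrun the electrocyclisation. The fallback builds the aryl–furan bond by cross-coupling instead of forming the six-membered ring. It sets out from compound 4: Suzuki–Miyaura coupling with commercial (2,5-dimethoxyphenyl)boronic acid (Pd(PPh3)4, K3PO4, dioxane/H2O, 70 °C) should give (1R)-1-[5-(2,5-dimethoxyphenyl)furan-3-yl]-4-methylpent-3-en-1-yl 3-methylbutanoate F3. Oxidative demethylation with (NH4)2Ce(NO3)6 in MeCN/H2O at 0 °C comes back to the route at compound 16.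

3. Step 1. Facial selectivity with the electron-poor heteroaryl aldehyde may be insufficient, or the bromofuran may suffer during the alkaline peroxide work-up. The fallback is a resolution instead of an asymmetric addition. It sets out from compound 1: allylmagnesium bromide in THF at −78 °C should give racemic 1-(5-bromofuran-3-yl)but-3-en-1-ol F4. Lipase-catalysed transesterification with vinyl acetate (immobilised Candida antarctica lipase B, hexane, rt) should acylate the (R)-enantiomer, as expected for an aryl/allyl carbinol, to give (1R)-1-(5-bromofuran-3-yl)but-3-en-1-yl acetate F5, which is separated from the unreacted (S)-alcohol. Methanolysis with K2CO3 in MeOH comes back to the route at compound 2.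

**Further compounds**
F1 | step 7 | lithium (1R)-1-(5-lithiofuran-3-yl)-4-methylpent-3-en-1-olate (dilithio species, not isolated) | CC(C)=CC[C@@H](O[Li])c1coc([Li])c1
F2 | step 7 | 4-hydroxy-3-{4-[(1R)-1-hydroxy-4-methylpent-3-en-1-yl]furan-2-yl}-4-vinylcyclobut-2-en-1-one | CC(C)=CC[C@@H](O)c1coc(C2=CC(=O)C2(O)C=C)c1
F3 | step 8 | (1R)-1-[5-(2,5-dimethoxyphenyl)furan-3-yl]-4-methylpent-3-en-1-yl 3-methylbutanoate | CC(C)=CC[C@@H](OC(=O)CC(C)C)c1coc(-c2cc(OC)ccc2OC)c1
F4 | step 1 | racemic 1-(5-bromofuran-3-yl)but-3-en-1-ol | C=CCC(O)c1coc(Br)c1
F5 | step 1 | (1R)-1-(5-bromofuran-3-yl)but-3-en-1-yl acetate | C=CC[C@@H](OC(C)=O)c1coc(Br)c1
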